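If a species falls by the same share each hour, one time constant tells how much of it is left at any later time. In this flask starting material gives target, but in the readings the two together fall short of the charge. The beta run is this very flask so far, and the epsilon run is the same charge, colder.

| flask | starting material | temperature | remark | time |
|---|---|---|---|---|
| beta | 0.36 M | 5 °C | the very flask that is asked about, followed so far |  |
| epsilon | 0.36 M | −10 °C | run made earlier |  |
| flask | 0.36 M | 5 °C |  | 10 h |

| run | time / h | target / % | starting material / % |
|---|---|---|---|
| beta | 1.50 | 30 | 34 |
| beta | 3.00 | 29 | 11 |
| beta | 5.00 | 24 | 3 |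
| beta | 6.00 | 27 | 2 |
| epsilon | 3.00 | 13 | 79 |
| epsilon | 6.00 | 19 | 64 |
| epsilon | 10.0 | 26 | 45 |
| epsilon | 12.0 | 26 | 39 |

(each reading ± 1.5 percentage points)

- target that was removed still counts
- additions bring no volume worth counting

- teal: change nothing and wait 3.0 h more
- grey: at 10 h raise the temperature by 15 K, then wait 3.0 h
- amber: at 10 h add starting material, 50.0% of the amount charged, then wait 3.0 h
- violet: at 10 h take out 90% of the target then present, then wait 3.0 h

- target, in percent of the starting material first charged, at 10 h
- what to do for the largest gain in target; "none" if nothing gains more than 2 percentage points (teal / grey / amber / violet / none)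
- target present, with what was taken out counted in, in percent of the starting material first charged, after amber
- target present, with what was taken out counted in, in percent of the starting material first charged, after violet

By target, the two runs look nearly the same: the epsilon run ends at 26%, the beta run at 27%. Starting material tells them apart. Read between 1.50 h and 5.00 h of the beta run, its first-order lifetime, the time in which it falls by the factor e, is:

lifetime, beta = (5.00 h − 1.50 h) / ln(34% / 3%) = 1.44 h

lifetime, epsilon = (12.0 h − 3.00 h) / ln(79% / 39%) = 12.7 h

These are readings and carry their scatter. The epsilon run stops within its first lifetime, with 39% of starting material still feeding target. The beta run has 2% left at 6.00 h, so its target is close to the end of its feed. For the flask at 10 h, this reckoning gives: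

share left = exp(−10 h / 1.44 h) = 0.0964%

Target in the flask therefore has hardly any feed left, and this reckoning expects it no higher than the late readings, 24% and 27%. Amber restores the feed, and 3.0 h is 2.08 lifetimes, so this reckoning expects starting material to react in an amount of about 43.8% of the first charge. This reckoning leans to amber.

The forecast gives 26%, chooses amber, and expects 40% after amber and 39.5% after violet: “Waiting gains nothing, and warming barely shifts the equilibrium.”

The flask gives 20.5% at 10 h. The best option is grey, gaining 21 percentage points against 14 points for amber, with 34.2% after amber and 30.3% after violet.

    starting material ⇌ other conformer (K = 1.10, k = 0.150 h⁻¹, Ea = 89.0 kJ mol⁻¹, ΔH = 2.00 kJ mol⁻¹)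
    starting material → target (k = 0.460 h⁻¹, Ea = 87.0 kJ mol⁻¹)
    other conformer → isomer of the product (k = 19.0 h⁻¹, Ea = 75.0 kJ mol⁻¹)
    target ⇌ isomer of the product (K = 3.10, k = 0.350 h⁻¹, Ea = 86.0 kJ mol⁻¹, ΔH = −54.0 kJ mol⁻¹)
    starting material + target → side product (k = 0.840 M⁻¹ h⁻¹, Ea = 66.0 kJ mol⁻¹)
    (constants at 5 °C)

In the flask at 10.0 h, isomer of the product holds 59.6% and target 20.5%, while starting material stands at 0.11% against the reckoned 0.0964%. The same flask read at 4.0 h has passed 2.78 lifetimes, so the reckoning leaves 6.22% of starting material. That flask holds 6.3%, and its target stands at 29.0%.

The readings stem from a simulated flask for an exercise; scatter was added.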